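The oxolane (O1, C2 aryl, C3 bearing C6, C4 oxygen, C5) is cut at O1–C2 and C3–C6. The key step exploits the fact that C2 and C3 of this ring map onto an aryl alkyne, with the C4 carbinol propargylic and C5 a free CH2OH. In one operation it adds the C5 hydroxyl to C2, carbonylates the vinyl–palladium bond at C3 and closes the ring as a 4,5-dihydrofuran-3-carboxylate. The precursor is (2R)-2-silyloxy-4-(3,4-dimethoxyphenyl)but-3-yn-1-ol, its stereocentre set by asymmetric transfer hydrogenation of an ynone. C4 then steers hydrogen to the opposite face of C2=C3, giving the all-cis ring.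

Key step: step 6

Remark: the CIP label at C3 is R while C4 carries O–Si and becomes S in the target only because O–H ranks below O–C; the geometry (aryl, C6 and the C4 oxygen all cis) is the same throughout.

Step 1
Reactants: 1 2-chloro-N-methoxy-N-methylacetamide; 2 4-methoxybenzyl alcohol
Product: 4 N-methoxy-2-[(4-methoxyphenyl)methoxy]-N-methylacetamide, via sodium (4-methoxyphenyl)methanolate 3 (not isolated)
Conditions: NaH, Bu4NI (cat.), THF, 0 °C to rt
Reagents that add atoms: none
Why: Williamson ether synthesis, in which the alkoxide displaces the activated α-chloride by SN2 while the N-methoxy-N-methylamide is inert to alkoxide.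

Step 2
Reactants: 5 4-ethynyl-1,2-dimethoxybenzene; 4 N-methoxy-2-[(4-methoxyphenyl)methoxy]-N-methylacetamide
Product: 8 4-(3,4-dimethoxyphenyl)-1-[(4-methoxyphenyl)methoxy]but-3-yn-2-one, via lithium (3,4-dimethoxyphenyl)acetylide 6 (not isolated), via tetrahedral lithium hemiaminal adduct 7 (not isolated)
Conditions: n-BuLi, THF, −78 °C; then 4, −78 to 0 °C; aq NH4Cl
Reagents that add atoms: none
Why: Weinreb ketone synthesis, in which the N,O-chelated tetrahedral adduct persists until the quench so that only one acetylide adds.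

Step 3
Reactants: 8 4-(3,4-dimethoxyphenyl)-1-[(4-methoxyphenyl)methoxy]but-3-yn-2-one
Product: 9 (2R)-4-(3,4-dimethoxyphenyl)-1-[(4-methoxyphenyl)methoxy]but-3-yn-2-ol
Conditions: Ru[(S,S)-TsDPEN](p-cymene) (1 mol%), i-PrOH, rt
Reagents that add atoms: none
Why: Asymmetric transfer hydrogenation of an alkynyl ketone (Noyori type), in which the alkynyl group lies next to the cymene ligand in the six-membered hydride/proton transfer, so the (S,S)-catalyst should give the arrangement known for (S)-4-arylbut-3-yn-2-ols, named R here because CH2OPMB outranks the alkynyl carbon.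

Step 4
Reactants: 9 (2R)-4-(3,4-dimethoxyphenyl)-1-[(4-methoxyphenyl)methoxy]but-3-yn-2-ol
Product: 10 tert-butyl{[(2R)-4-(3,4-dimethoxyphenyl)-1-[(4-methoxyphenyl)methoxy]but-3-yn-2-yl]oxy}dimethylsilane
Conditions: TBSCl, imidazole, DMF, rt
Reagents that add atoms: tert-butyldimethylsilyl chloride, CC(C)(C)[Si](C)(C)Cl
Why: Imidazole-promoted silylation of a secondary alcohol, which leaves the C–O bond and hence the stereocentre untouched.

Step 5
Reactants: 10 tert-butyl{[(2R)-4-(3,4-dimethoxyphenyl)-1-[(4-methoxyphenyl)methoxy]but-3-yn-2-yl]oxy}dimethylsilane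
Product: 11 (2R)-2-(tert-butyldimethylsilyloxy)-4-(3,4-dimethoxyphenyl)but-3-yn-1-ol
Conditions: DDQ, CH2Cl2/pH 7 buffer (10:1), 0 °C
Reagents that add atoms: none
Why: Oxidative cleavage of a 4-methoxybenzyl ether by DDQ in wet solvent, which should spare the silyl ether, the alkyne and the dimethoxyarene (no benzylic C–H) and, being neutral, should not move the silyl group to the primary oxygen.

Step 6
Reactants: 11 (2R)-2-(tert-butyldimethylsilyloxy)-4-(3,4-dimethoxyphenyl)but-3-yn-1-ol; 12 carbon monoxide; 13 methanol (also the solvent)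
Product: 16 methyl (4R)-4-(tert-butyldimethylsilyloxy)-2-(3,4-dimethoxyphenyl)-4,5-dihydrofuran-3-carboxylate, via vinylpalladium iodide 14 (not isolated), via acylpalladium iodide 15 (not isolated)
Conditions: PdI2 (2 mol%), KI (20 mol%), CO/air 4:1 (40 atm), MeOH, 60 °C
Reagents that add atoms: none
Why: Iodide-ligated divalent palladium coordinates the C2≡C3 alkyne, the C5 hydroxyl attacks C2 anti to the metal to give vinylpalladium iodide 14, CO inserts into the C3–Pd bond to give acylpalladium iodide 15, and methanolysis releases ester 16, HI and zerovalent palladium, which O2 and HI return to PdI2. The closest known reaction type is the PdI2/KI-catalysed oxidative heterocyclization–alkoxycarbonylation of 3-yne-1,2-diols, which gives furan-3-carboxylates by the same sequence followed by dehydration; here the C4 oxygen is silylated so that the sequence should stop at the dihydrofuran. The one ring (O1–C2–C3–C4–C5) closes in the 5-endo-dig mode, with both alkyne carbons ending inside it. No stereocentre is created, and C4 is carried through unchanged because no bond to it is made or broken. The step needs oxygen attack at C2 and carbonylation faster than protodepalladation or acid-promoted loss of silanol to the furan: the electron-rich dimethoxyphenyl group polarizes the alkyne toward attack at C2 (attack at C3 would need a four-membered ring), the CO pressure favours insertion, and the poor leaving ability of the silyloxy group at moderate temperature should hold back aromatization.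

Step 7
Reactants: 16 methyl (4R)-4-(tert-butyldimethylsilyloxy)-2-(3,4-dimethoxyphenyl)-4,5-dihydrofuran-3-carboxylate
Product: 17 methyl (2R,3R,4R)-4-(tert-butyldimethylsilyloxy)-2-(3,4-dimethoxyphenyl)oxolane-3-carboxylate (all-cis)
Conditions: H2 (4 atm), 5% Rh/Al2O3, EtOAc, rt
Reagents that add atoms: none
Why: Heterogeneous syn hydrogenation of a tetrasubstituted enol ether, in which both hydrogens should arrive on the ring face opposite the bulky C4 silyloxy group, so that the aryl group at C2 and the ester at C3 end cis to each other and to the C4 oxygen; Rh/Al2O3 is chosen for its low tendency to cleave benzylic C–O bonds.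

Step 8
Reactants: 17 methyl (2R,3R,4R)-4-(tert-butyldimethylsilyloxy)-2-(3,4-dimethoxyphenyl)oxolane-3-carboxylate
Product: 19 [(2R,3R,4R)-4-(tert-butyldimethylsilyloxy)-2-(3,4-dimethoxyphenyl)oxolan-3-yl]methanol, via oxolane-3-carbaldehyde 18 (not isolated)
Conditions: LiAlH4, THF, −20 to 0 °C; then Na2SO4·10H2O
Reagents that add atoms: none
Why: Hydride reduction of an ester through the aldehyde, in which carbonyl addition at low temperature should outrun enolization, so that C3 is not epimerized and neither β-oxygen is eliminated.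

Step 9
Reactants: 19 [(2R,3R,4R)-4-(tert-butyldimethylsilyloxy)-2-(3,4-dimethoxyphenyl)oxolan-3-yl]methanol; 20 3,4-dimethoxybenzoyl chloride
Product: 21 [(2R,3R,4R)-4-(tert-butyldimethylsilyloxy)-2-(3,4-dimethoxyphenyl)oxolan-3-yl]methyl 3,4-dimethoxybenzoate
Conditions: Et3N, DMAP (cat.), CH2Cl2, 0 °C to rt
Reagents that add atoms: none
Why: DMAP-catalysed acylation of a primary alcohol by an acid chloride, which touches no stereocentre and leaves the silyl ether in place.

Step 10
Reactants: 21 [(2R,3R,4R)-4-(tert-butyldimethylsilyloxy)-2-(3,4-dimethoxyphenyl)oxolan-3-yl]methyl 3,4-dimethoxybenzoate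
Product: 22 [(2R,3S,4R)-2-(3,4-dimethoxyphenyl)-4-hydroxyoxolan-3-yl]methyl 3,4-dimethoxybenzoate
Conditions: HF·pyridine, pyridine/THF, 0 °C to rt
Reagents that add atoms: none
Why: Fluoride-mediated desilylation under buffered acidic conditions, which frees the C4 hydroxyl without forming an alkoxide and should therefore not move the ester from the C6 oxygen to the cis C4 oxygen.

Compound list
1 | 2-chloro-N-methoxy-N-methylacetamide | CON(C)C(=O)CCl | starting material
2 | 4-methoxybenzyl alcohol | COc1ccc(CO)cc1 | starting material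
3 | sodium (4-methoxyphenyl)methanolate | [Na+].[O-]Cc1ccc(OC)cc1 | intermediate
4 | N-methoxy-2-[(4-methoxyphenyl)methoxy]-N-methylacetamide | CON(C)C(=O)COCc1ccc(OC)cc1 | intermediate
5 | 4-ethynyl-1,2-dimethoxybenzene | C#Cc1ccc(OC)c(OC)c1 | starting material
6 | lithium (3,4-dimethoxyphenyl)acetylide | [Li]C#Cc1ccc(OC)c(OC)c1 | intermediate
7 | lithium 4-(3,4-dimethoxyphenyl)-2-[methoxy(methyl)amino]-1-[(4-methoxyphenyl)methoxy]but-3-yn-2-olate (tetrahedral adduct, configuration at C2 not controlled) | COc1ccc(C#CC(O[Li])(COCc2ccc(OC)cc2)N(C)OC)cc1OC | intermediate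
8 | 4-(3,4-dimethoxyphenyl)-1-[(4-methoxyphenyl)methoxy]but-3-yn-2-one | COc1ccc(C#CC(=O)COCc2ccc(OC)cc2)cc1OC | intermediate
9 | (2R)-4-(3,4-dimethoxyphenyl)-1-[(4-methoxyphenyl)methoxy]but-3-yn-2-ol | COc1ccc(C#C[C@@H](O)COCc2ccc(OC)cc2)cc1OC | intermediate
10 | tert-butyl{[(2R)-4-(3,4-dimethoxyphenyl)-1-[(4-methoxyphenyl)methoxy]but-3-yn-2-yl]oxy}dimethylsilane | COc1ccc(C#C[C@@H](O[Si](C)(C)C(C)(C)C)COCc2ccc(OC)cc2)cc1OC | intermediate
11 | (2R)-2-(tert-butyldimethylsilyloxy)-4-(3,4-dimethoxyphenyl)but-3-yn-1-ol | COc1ccc(C#C[C@@H](O[Si](C)(C)C(C)(C)C)CO)cc1OC | intermediate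
12 | carbon monoxide | [C-]#[O+] | starting material
13 | methanol | CO | starting material
14 | iodo[(4S)-4-(tert-butyldimethylsilyloxy)-2-(3,4-dimethoxyphenyl)-4,5-dihydrofuran-3-yl]palladium (C4 arranged as in 11, label S because the Pd-bearing carbon outranks C5; further iodide or CO ligands not drawn) | I[Pd]C1=C(c2ccc(OC)c(OC)c2)OC[C@@H]1O[Si](C)(C)C(C)(C)C | intermediate
15 | iodo{[(4R)-4-(tert-butyldimethylsilyloxy)-2-(3,4-dimethoxyphenyl)-4,5-dihydrofuran-3-yl]carbonyl}palladium (further ligands not drawn) | I[Pd]C(=O)C1=C(c2ccc(OC)c(OC)c2)OC[C@@H]1O[Si](C)(C)C(C)(C)C | intermediate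
16 | methyl (4R)-4-(tert-butyldimethylsilyloxy)-2-(3,4-dimethoxyphenyl)-4,5-dihydrofuran-3-carboxylate | COC(=O)C1=C(c2ccc(OC)c(OC)c2)OC[C@@H]1O[Si](C)(C)C(C)(C)C | intermediate
17 | methyl (2R,3R,4R)-4-(tert-butyldimethylsilyloxy)-2-(3,4-dimethoxyphenyl)oxolane-3-carboxylate | COC(=O)[C@H]1[C@@H](O[Si](C)(C)C(C)(C)C)CO[C@H]1c1ccc(OC)c(OC)c1 | intermediate
18 | (2R,3R,4R)-4-(tert-butyldimethylsilyloxy)-2-(3,4-dimethoxyphenyl)oxolane-3-carbaldehyde | O=C[C@H]1[C@@H](O[Si](C)(C)C(C)(C)C)CO[C@H]1c1ccc(OC)c(OC)c1 | intermediate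
19 | [(2R,3R,4R)-4-(tert-butyldimethylsilyloxy)-2-(3,4-dimethoxyphenyl)oxolan-3-yl]methanol | OC[C@H]1[C@@H](O[Si](C)(C)C(C)(C)C)CO[C@H]1c1ccc(OC)c(OC)c1 | intermediate
20 | 3,4-dimethoxybenzoyl chloride | COc1ccc(C(Cl)=O)cc1OC | starting material
21 | [(2R,3R,4R)-4-(tert-butyldimethylsilyloxy)-2-(3,4-dimethoxyphenyl)oxolan-3-yl]methyl 3,4-dimethoxybenzoate | COc1ccc(C(=O)OC[C@H]2[C@@H](O[Si](C)(C)C(C)(C)C)CO[C@H]2c2ccc(OC)c(OC)c2)cc1OC | intermediate
22 | [(2R,3S,4R)-2-(3,4-dimethoxyphenyl)-4-hydroxyoxolan-3-yl]methyl 3,4-dimethoxybenzoate | COc1ccc(C(=O)OC[C@H]2[C@@H](O)CO[C@H]2c2ccc(OC)c(OC)c2)cc1OC | target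

Total step count: 10. Longest linear sequence: 10 steps (1 and 2 through 22; 5, 12, 13 and 20 enter along the way).

Steps most likely to fail

Step 6. After ring closure the silyloxy group may be lost under the acid that the catalytic cycle produces, aromatizing the ring to a furan, or protodepalladation may compete with CO insertion. The fallback separates ring closure from carbonylation and uses two known reactions. It sets out from 11: 5-endo-dig iodocyclization (I2, NaHCO3, MeCN, 0 °C) should give tert-butyl{[(3S)-5-(3,4-dimethoxyphenyl)-4-iodo-2,3-dihydrofuran-3-yl]oxy}dimethylsilane F1 under basic conditions. Palladium-catalysed methoxycarbonylation of this vinyl iodide (Pd(OAc)2, dppf, CO 1 atm, Et3N, MeOH/DMF, 50 °C) then returns to the route at 16.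

Step 7. Hydrogen uptake by the tetrasubstituted push–pull alkene may be slow or poorly face-selective, and forcing it may bring over-reduction of the arene or hydrogenolysis of the benzylic C2–O1 bond. The fallback changes the order of reduction. It sets out from 16: i-Bu2AlH (CH2Cl2, −78 °C) should reduce the ester to [(4R)-4-(tert-butyldimethylsilyloxy)-2-(3,4-dimethoxyphenyl)-4,5-dihydrofuran-3-yl]methanol F2, an electron-rich enol ether with a coordinating hydroxymethyl group. Hydroxyl-assisted homogeneous hydrogenation ([Ir(cod)(PCy3)(py)]PF6, H2, CH2Cl2) should then add hydrogen anti to the silyloxy group without touching the arene or the benzylic ether. This returns to the route at 19 and makes step 8 unnecessary.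

Step 10. Once the C4 hydroxyl is free, the ester may migrate from the C6 oxygen to the cis C4 oxygen, or desilylation of the hindered secondary ether may be slow enough to invite it. The fallback removes silicon before the ester is present. It sets out from 19: Bu4NF (THF, rt) should give (3R,4S,5R)-5-(3,4-dimethoxyphenyl)-4-(hydroxymethyl)oxolan-3-ol F3. Selective acylation of its primary hydroxyl with 20 (2,4,6-collidine, CH2Cl2, −40 °C) relies on the primary-over-secondary rate difference and returns to the route at 22, replacing steps 9 and 10.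

Further compounds
F1 | step 6 | tert-butyl{[(3S)-5-(3,4-dimethoxyphenyl)-4-iodo-2,3-dihydrofuran-3-yl]oxy}dimethylsilane | IC1=C(c2ccc(OC)c(OC)c2)OC[C@@H]1O[Si](C)(C)C(C)(C)C
F2 | step 7 | [(4R)-4-(tert-butyldimethylsilyloxy)-2-(3,4-dimethoxyphenyl)-4,5-dihydrofuran-3-yl]methanol | OCC1=C(c2ccc(OC)c(OC)c2)OC[C@@H]1O[Si](C)(C)C(C)(C)C
F3 | step 10 | (3R,4S,5R)-5-(3,4-dimethoxyphenyl)-4-(hydroxymethyl)oxolan-3-ol | OC[C@H]1[C@@H](O)CO[C@H]1c1ccc(OC)c(OC)c1
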